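## Retrosynthetic overview

1. No ring is built. Ring A (benzene) and ring B (pyranone) come together in umbelliferone 1; only C8–H (Duff formylation through aldimine 2 to aldehyde 3) and O7–H (methylation to 4) are changed.
2. Key disconnection: the side-chain bond C1'–C2', joining two carbonyl-derived carbons. Aldehyde 4 is the acceptor and isobutyraldehyde 5 becomes an isobutyryl anion equivalent on a chiral triazolylidene, giving (R)-acyloin 6 and the only stereocentre in one catalytic step.
3. Last disconnection: the ester C–O bond, 6 + 3-methylbut-2-enoyl chloride 7 → target 8.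

Assumption: the (5aS,10bR) antipode of the triazolium salt is taken to give the (R)-acyloin; the sense is checked on the first run (chiral HPLC, Mosher ester) and the commercial (5aR,10bS) salt is used instead if it is the opposite.

## Route

Step 1
Reactants: 1 umbelliferone (7-hydroxy-2H-chromen-2-one)
Product: 3 7-hydroxy-2-oxo-2H-chromene-8-carbaldehyde, via 7-hydroxy-8-(iminomethyl)-2H-chromen-2-one 2 (not isolated)
Conditions: hexamethylenetetramine (3 equiv), CF3CO2H, 90 °C, 12 h; then 1 M HCl, 60 °C, 1 h
Reagents that add atoms: hexamethylenetetramine, C1N2CN3CN1CN(C2)C3; water, O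
Why: Duff formylation (aminomethylation ortho to the phenol, internal hydride shift to the aldiminium, hydrolysis), which goes to C8 rather than C6 because C8 is the more nucleophilic ortho position of a 7-hydroxycoumarin, as C1 is in 2-naphthol; no stereocentre is involved.

Step 2
Reactants: 3 7-hydroxy-2-oxo-2H-chromene-8-carbaldehyde
Product: 4 7-methoxy-2-oxo-2H-chromene-8-carbaldehyde
Conditions: MeI (1.5 equiv), K2CO3 (2 equiv), DMF, 25 °C, 6 h
Reagents that add atoms: iodomethane, CI
Why: Williamson ether synthesis, SN2 of the acidic ortho-formyl phenoxide on MeI, under conditions that leave the lactone and the non-enolisable aldehyde untouched; no stereocentre is involved.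

Step 3
Reactants: 4 7-methoxy-2-oxo-2H-chromene-8-carbaldehyde; 5 2-methylpropanal
Product: 6 8-[(1R)-1-hydroxy-3-methyl-2-oxobutyl]-7-methoxy-2H-chromen-2-one
Conditions: 2-methylpropanal (3 equiv), (5aS,10bR)-2-(pentafluorophenyl)-5a,10b-dihydro-4H,6H-indeno[2,1-b][1,2,4]triazolo[4,3-d][1,4]oxazin-2-ium tetrafluoroborate (10 mol %), iPr2NEt (0.5 equiv), CH2Cl2, 25 °C, 48 h, argon; then recrystallisation (EtOAc–hexane) to ≥98% ee
Reagents that add atoms: none
Why: Proposed new method: an enantioselective crossed benzoin (acyloin) reaction of a branched aliphatic donor with a 2,6-disubstituted aryl acceptor, whose closest known reaction type is the triazolylidene-catalysed chemoselective crossed benzoin of aliphatic aldehydes with ortho-substituted benzaldehydes, where chiral triazolium salts already give useful ee; the carbene adds only to unhindered 5, because 4 is flanked by OMe and the ring oxygen and can form neither its own enaminol nor a homo-benzoin, the enaminol is an isobutyryl anion equivalent that attacks the Si face of the formyl group of 4 left open by the indane backbone and the C6F5 ring, and release of the carbene from the hindered adduct is practically irreversible, so the (R)-carbinol is set in the C–C bond-forming step and, the reaction being a pure addition, every atom of 4 and 5 ends up in 6.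

Step 4
Reactants: 6 8-[(1R)-1-hydroxy-3-methyl-2-oxobutyl]-7-methoxy-2H-chromen-2-one; 7 3-methylbut-2-enoyl chloride
Product: 8 (1R)-1-(7-methoxy-2-oxo-2H-chromen-8-yl)-3-methyl-2-oxobutyl 3-methylbut-2-enoate
Conditions: 3-methylbut-2-enoyl chloride (1.5 equiv), pyridine (3 equiv), 4-(dimethylamino)pyridine (5 mol %), CH2Cl2, 0 °C, 3 h
Reagents that add atoms: none
Why: O-acylation by nucleophilic acyl substitution through the acylpyridinium ion; the C1'–O bond is never broken, so the (R) centre is retained, and the weak base at 0 °C neither enolises the α-acyloxy ketone nor turns the acyl chloride into a vinylketene.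

## Compound list

1 | umbelliferone (7-hydroxy-2H-chromen-2-one) | O=c1ccc2ccc(O)cc2o1 | starting material
2 | 7-hydroxy-8-(iminomethyl)-2H-chromen-2-one (Duff aldimine, drawn as the parent imine; in the flask it is N-protonated and still carries aminomethyl residues) | N=Cc1c(O)ccc2ccc(=O)oc12 | intermediate
3 | 7-hydroxy-2-oxo-2H-chromene-8-carbaldehyde | O=Cc1c(O)ccc2ccc(=O)oc12 | intermediate
4 | 7-methoxy-2-oxo-2H-chromene-8-carbaldehyde | COc1ccc2ccc(=O)oc2c1C=O | intermediate
5 | 2-methylpropanal (isobutyraldehyde) | CC(C)C=O | starting material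
6 | 8-[(1R)-1-hydroxy-3-methyl-2-oxobutyl]-7-methoxy-2H-chromen-2-one | COc1ccc2ccc(=O)oc2c1[C@@H](O)C(=O)C(C)C | intermediate
7 | 3-methylbut-2-enoyl chloride | CC(C)=CC(=O)Cl | starting material
8 | (1R)-1-(7-methoxy-2-oxo-2H-chromen-8-yl)-3-methyl-2-oxobutyl 3-methylbut-2-enoate | COc1ccc2ccc(=O)oc2c1[C@@H](OC(=O)C=C(C)C)C(=O)C(C)C | target

## Step count and risks

Total step count: 4. Longest linear sequence: 4 (1 → 3 → 4 → 6 → 8).

Steps most likely to fail, in order of risk:

1. Step 3. A branched donor and a doubly ortho-substituted acceptor may couple slowly, and the ee may be modest. The fallback sets out from 4 and comes back at 6, and uses a nitronate as the isobutyryl anion equivalent. Aldehyde 4 undergoes an asymmetric nitroaldol reaction with 2-methyl-1-nitropropane (CC(C)C[N+](=O)[O-]), Cu(OAc)2·H2O (10 mol %) and 2,2'-(propane-2,2-diyl)bis(8,8a-dihydro-3aH-indeno[1,2-d]oxazole) (11 mol %, the antipode that gives the 1R alcohol) in EtOH at 0–25 °C. This gives 8-[(1R)-1-hydroxy-3-methyl-2-nitrobutyl]-7-methoxy-2H-chromen-2-one F1 as both C2' epimers, which converge. A reductive Nef reaction of F1 (aqueous TiCl3, NH4OAc, THF, 25 °C) then turns CH–NO2 into C=O and gives 6.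

2. Step 4. The hindered carbinol may acylate slowly, and the acidic C1'–H may epimerise or the acyl chloride isomerise to the 3-enoate. The fallback sets out from 4 and comes back at 8, and makes the ester by SN2 at carbon instead of acyl transfer at oxygen. Step 3 is run with the antipode of the triazolium salt to give 8-[(1S)-1-hydroxy-3-methyl-2-oxobutyl]-7-methoxy-2H-chromen-2-one F2. F2 is esterified under Mitsunobu conditions (3-methylbut-2-enoic acid, PPh3, diisopropyl azodicarboxylate, toluene, 0 °C) with inversion at C1' to give 8, with no acyl chloride and no amine base.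

3. Step 1. The Duff reaction often gives modest yields and some C6 isomer. The fallback sets out from 1 and comes back at 4, and replaces electrophilic formylation by halogenation and carbonylation. Iodination of 1 (I2, KI, aqueous NH3, 25 °C) gives 7-hydroxy-8-iodo-2H-chromen-2-one F3. Methylation (MeI, K2CO3, DMF, 25 °C) gives 8-iodo-7-methoxy-2H-chromen-2-one F4. Reductive carbonylation of F4 (PdCl2(PPh3)2 3 mol %, CO 1 atm, HCO2Na, DMF, 100 °C) gives 4.

## Further compounds

F1 | step 3 | 8-[(1R)-1-hydroxy-3-methyl-2-nitrobutyl]-7-methoxy-2H-chromen-2-one | COc1ccc2ccc(=O)oc2c1[C@@H](O)C([N+](=O)[O-])C(C)C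
F2 | step 4 | 8-[(1S)-1-hydroxy-3-methyl-2-oxobutyl]-7-methoxy-2H-chromen-2-one | COc1ccc2ccc(=O)oc2c1[C@H](O)C(=O)C(C)C
F3 | step 1 | 7-hydroxy-8-iodo-2H-chromen-2-one | Oc1ccc2ccc(=O)oc2c1I
F4 | step 1 | 8-iodo-7-methoxy-2H-chromen-2-one | COc1ccc2ccc(=O)oc2c1I
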